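A direct plan would build ring A onto a five-membered ring by an amino-acid-mediated Robinson annulation to enedione A1 and carry the hydrindane to the α′-hydroxy vinyl ketone A2.
It would then attach the side chain by a nickel-catalysed reductive coupling with a 2-alkynoate, enlarge the five-membered ring to ring B by an α-ketol shift to acyloin A3, methylenate, isomerise the alkene, benzoylate both hydroxyls to dibenzoate A4 and saponify selectively.
Its weakest step would be the reductive enone–alkynoate coupling of A2: it has no precedent for this substrate pair, yet the C12–C13 bond, its regiochemistry and the 13E geometry would all depend on it.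
Next would be the ketol shift to A3: the C9 configuration and the choice of migrating carbon would rest on a conformational preference in a reversible rearrangement, so a stereocentre would be left to chance.
Last would be the final ester differentiation of A4 on the most precious material: hydroxide would have to cleave a methyl enoate and a 3-benzoate but spare the tertiary 9-benzoate, after a double benzoylation with strong base next to the enoate.
It would also spend a ketal on/off pair and a methylenation/isomerisation pair for little gain in complexity.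

**Plan of the new route**
The retrosynthesis cuts the 9-O–benzoyl bond and C14–C15, returns the Δ7-9α-ol to an 8α,9α-epoxy-7-ketone (Wharton), the 8-en-7-one to a C9 ketone plus a C11 nucleophile, and then cuts C3–C4 of ring A.
The enabling feature is that C4 is a gem-dimethyl carbon between C5–H and the oxygenated C3, so it can be a tertiary radical born from an isopropenyl group. The rest (C5, C6, C7=C8 with C17, C9=O, C10) is the ring of (R)-carvone, whose stereocentre is C5 and whose ten carbons are all kept.
Ring B therefore exists from the start; ring A is closed second, by addition of the C4 radical to a C3 nitrile, with the trans fusion fixed beforehand by two α′-alkylations.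
C9 is set by α-face epoxidation of a locked trans-decalin enone, not by an equilibrium. The chain comes from a Grignard addition and a zirconium-catalysed carboalumination (13E by syn addition). Only one benzoate is ever made, so no reductive coupling, ketol shift or selective saponification arises.

Key step: step 4

Assumption: the second α′-alkylation of carvone takes place anti to the neighbouring isopropenyl group, as is usual for 6-alkylcarvones. Labdane numbering and α/β descriptors are used for all bicyclic compounds.

**Step 1**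
Reactants: 1 (R)-(–)-carvone
Product: 2 (5R)-2,6-dimethyl-5-(prop-1-en-2-yl)cyclohex-2-en-1-one (6-methylcarvone; C6 epimers)
Conditions: LiN(i-Pr)2 (1.1 equiv), THF, −78 °C; MeI (1.5 equiv), −78 → 0 °C
Reagents that add atoms: iodomethane, CI
Why: Kinetic α′-enolate formation and C-methylation (enolate alkylation); the new C6 centre forms as an epimer mixture that is erased when the same carbon is enolised again in step 2.

**Step 2**
Reactants: 2 6-methylcarvone; 3 allyl bromide
Product: 4 (5S,6S)-2,6-dimethyl-6-(prop-2-en-1-yl)-5-(prop-1-en-2-yl)cyclohex-2-en-1-one (allyl trans to isopropenyl)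
Conditions: LiN(i-Pr)2 (1.2 equiv), THF, −78 → 0 °C; 3 (2 equiv), DMPU, −78 → 23 °C
Reagents that add atoms: none
Why: Second α′-enolate alkylation, in which allyl bromide approaches the planar enolate anti to the adjacent isopropenyl group, so the allyl arm (future C1–C3) ends trans and the methyl (future C20) cis to the future C4, as a trans ring fusion requires.

**Step 3**
Reactants: 4 allyl ketone
Product: 6 3-[(1S,6S)-1,3-dimethyl-2-oxo-6-(prop-1-en-2-yl)cyclohex-3-en-1-yl]propanenitrile, via aldehyde 5 (not isolated)
Conditions: PdCl2(PhCN)2 (10 mol %), CuCl2·2H2O (10 mol %), AgNO2 (5 mol %), O2 (1 atm), t-BuOH–MeNO2 (15:1), 23 °C; filter through silica, concentrate; then I2 (1.3 equiv), 28% aq. NH3, THF, 23 °C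
Reagents that add atoms: ammonia, N
Why: Nitrite-modified, aldehyde-selective Wacker oxidation of the monosubstituted alkene (the 1,1-disubstituted isopropenyl group and the enone are inert), then oxidative conversion of the crude aldehyde to the nitrile with iodine in aqueous ammonia via the N-iodo aldimine; no stereocentre is affected.

**Step 4**
Reactants: 6 alkenyl nitrile
Product: 8 11,12,13,14,15,16-hexanorlabd-7-ene-3,9-dione (5α-H; 10β-CH3; trans-fused), via ketimine 7 (not isolated)
Conditions: Fe(acac)3 (0.5 equiv), PhSiH3 (2.5 equiv), EtOH (0.02 M, degassed), 60 °C; then 1 M HCl–THF, 23 °C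
Reagents that add atoms: water, O
Why: Iron hydride formed from Fe(acac)3 and PhSiH3 transfers a hydrogen atom to the CH2 terminus of the isopropenyl group (Markovnikov MHAT), the resulting tertiary C4 radical, now carrying both methyls, adds to the nitrile carbon C3, and the iminyl radical is reduced and protonated to the N–H ketimine that acid hydrolyses to the C3 ketone. The closest known reaction type is the iron-hydride HAT cyclisation of alkenyl nitriles to cyclic ketones, which tolerates α-quaternary centres. Ring A closes by C3–C4 bond formation in the 6-exo-dig mode through a chair in which the radical-bearing carbon on C5 and the cyanoethyl arm on C10 are both equatorial on ring B. No new stereocentre is formed (C4 bears two methyls, C3 is sp2); the trans ring fusion follows from the trans arrangement of the two arms set in step 2, and C5 comes from carvone. The step needs HAT at the electron-rich 1,1-disubstituted alkene and not at the conjugated C7=C8, and cyclisation ahead of reduction or intermolecular addition to the enone: the α-methylated, electron-poor enone is a slow hydrogen-atom acceptor and a poor radical trap, HAT to hindered alkenes is reversible so the radical is regenerated, and high dilution suppresses bimolecular paths.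

**Step 5**
Reactants: 8 ene-dione
Product: 9 3β-hydroxy-11,12,13,14,15,16-hexanorlabd-7-en-9-one
Conditions: NaBH4 (0.35 equiv), MeOH–CH2Cl2 (1:1), −20 °C
Reagents that add atoms: none
Why: Chemoselective borohydride reduction of the saturated C3 ketone beside the more hindered, conjugated C9 carbonyl (as in mono-reduction of Wieland–Miescher-type enediones), with axial hydride delivery from the α face, away from the 4β- and 10β-methyls, giving the equatorial 3β-alcohol as for 4,4-dimethyl-3-oxo triterpenoids.

**Step 6**
Reactants: 9 hydroxy enone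
Product: 10 3β-(tert-butyldimethylsilyloxy)-11,12,13,14,15,16-hexanorlabd-7-en-9-one
Conditions: TBSOTf (1.3 equiv), 2,6-lutidine (2 equiv), CH2Cl2, −78 → 0 °C
Reagents that add atoms: tert-butyldimethylsilyl trifluoromethanesulfonate, CC(C)(C)[Si](C)(C)OS(=O)(=O)C(F)(F)F
Why: Silylation of the hindered secondary alcohol with a silyl triflate and a non-nucleophilic base; no stereocentre is touched.

**Step 7**
Reactants: 10 silyloxy enone; 11 (4-bromobut-1-yn-1-yl)trimethylsilane
Product: 13 3β-(tert-butyldimethylsilyloxy)-14-(trimethylsilyl)-15,16-dinor-9-epi-labd-7-en-13-yn-9-ol (9β-OH; chain α), via Grignard reagent 12 (not isolated)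
Conditions: 11 (3 equiv), Mg, THF, 23 → 40 °C; cannulate onto anhydrous CeCl3 (3 equiv), THF, −78 °C; add 10, −78 → 0 °C; aq. NH4Cl
Reagents that add atoms: none
Why: CeCl3-promoted 1,2-addition of the Grignard reagent to the hindered enone carbonyl (no α-hydrogen at C10), expected from the α face anti to the axial C10 methyl; the C9 configuration is immaterial because C9 becomes sp2 in step 8.

**Step 8**
Reactants: 13 tertiary allylic alcohol
Product: 14 3β-(tert-butyldimethylsilyloxy)-14-(trimethylsilyl)-15,16-dinorlabd-8-en-13-yn-7-one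
Conditions: pyridinium chlorochromate, (C5H5NH)[CrO3Cl] (3 equiv), 4 Å MS, CH2Cl2, 23 °C
Reagents that add atoms: pyridinium chlorochromate, [O-][Cr](=O)(=O)Cl.c1cc[nH+]cc1
Why: Dauben–Babler oxidative 1,3-transposition, in which the chromate ester of the tertiary allylic alcohol shifts [3,3] to C7 and is oxidised to the enone, as known for 1-alkyl-2,6,6-trimethylcyclohex-2-enols; the silyl ether and the silylalkyne are inert.

**Step 9**
Reactants: 14 transposed enone
Product: 16 8α,9α-epoxy-3β-(tert-butyldimethylsilyloxy)-15,16-dinorlabd-13-yn-7-one, via desilylated enone 15 (not isolated)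
Conditions: 30% H2O2 (10 equiv), 6 M NaOH (2 equiv), MeOH–THF (3:1), 0 → 40 °C
Reagents that add atoms: hydrogen peroxide, OO
Why: Weitz–Scheffer nucleophilic epoxidation, in which hydroperoxide adds to C9 axially on the α face of the locked trans-decalin enone, anti to the axial 10β-methyl, and the enolate closes on the same face to give the 8α,9α-epoxide (this fixes the C9–O bond of the target), while methanolic hydroxide also removes the alkynyl silyl group.

**Step 10**
Reactants: 16 epoxy ketone
Product: 19 3β-(tert-butyldimethylsilyloxy)-15,16-dinorlabd-7-en-13-yn-9α-ol, via hydrazone 17 (not isolated), via alkenyldiazene 18 (not isolated)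
Conditions: N2H4·H2O (5 equiv), AcOH (0.5 equiv), MeOH, 0 → 23 °C, under N2
Reagents that add atoms: none
Why: Wharton transposition, in which the C7 hydrazone opens the epoxide at C8 to an alkenyldiazene that loses N2, placing the alkene at C7=C8 and leaving the C9–O bond untouched, so the 9α configuration set in step 9 is retained.

**Step 11**
Reactants: 19 alkynol
Product: 21 3β-(tert-butyldimethylsilyloxy)-9α-hydroxylabda-7,13E-dien-15-oic acid, via alkenylalane 20 (not isolated)
Conditions: Me3Al (4 equiv), Cp2ZrCl2 (0.4 equiv), CH2Cl2, 0 → 23 °C; evaporate volatiles; THF, n-BuLi (2.2 equiv), −78 °C; CO2 (gas), −78 → 0 °C; cold 1 M HCl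
Reagents that add atoms: trimethylaluminium, C[Al](C)C; carbon dioxide, O=C=O
Why: Negishi zirconium-catalysed carboalumination adds methyl and aluminium syn, methyl to the internal carbon, to give the (E)-2-methylalkenylalane, whose alanate is carboxylated with retention, so the 13E geometry follows from the mechanism; the tertiary hydroxyl is carried as its aluminium alkoxide.

**Step 12**
Reactants: 21 hydroxy acid
Product: 23 9α-benzoyloxy-3β-(tert-butyldimethylsilyloxy)labda-7,13E-dien-15-oic acid, via mixed anhydride 22 (not isolated)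
Conditions: KN(SiMe3)2 (2.3 equiv), THF, −78 °C; BzCl (3 equiv), −78 → 0 °C; then pyridine–H2O (4:1), 23 °C
Reagents that add atoms: benzoyl chloride, O=C(Cl)c1ccccc1
Why: Acylation of the potassium alkoxide of the hindered tertiary allylic alcohol with benzoyl chloride, the carboxylate protecting the enoate internally against γ-deprotonation and conjugate addition of the C9 alkoxide; the mixed anhydride formed at the carboxylate is hydrolysed by aqueous pyridine and no stereocentre is touched.

**Step 13**
Reactants: 23 silyl ether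
Product: 24 9α-benzoyloxy-3β-hydroxylabda-7,13E-dien-15-oic acid (CNP0288577.1)
Conditions: HF·pyridine, pyridine, THF, 0 → 40 °C
Reagents that add atoms: none
Why: Fluoride cleavage of the silyl ether under buffered conditions that should neither ionise the tertiary allylic benzoate nor isomerise the enoic acid; the 3β configuration was fixed in step 5.

**Compound list**
1 | (R)-(–)-carvone | CC1=CC[C@@H](C(C)=C)CC1=O | starting material
2 | (5R)-2,6-dimethyl-5-(prop-1-en-2-yl)cyclohex-2-en-1-one (6-methylcarvone, C6 epimers) | CC1=CC[C@@H](C(C)=C)C(C)C1=O | intermediate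
3 | allyl bromide | C=CCBr | starting material
4 | (5S,6S)-2,6-dimethyl-6-(prop-2-en-1-yl)-5-(prop-1-en-2-yl)cyclohex-2-en-1-one (allyl trans to isopropenyl) | CC1=CC[C@@H](C(C)=C)[C@](C)(CC=C)C1=O | intermediate
5 | 3-[(1S,6S)-1,3-dimethyl-2-oxo-6-(prop-1-en-2-yl)cyclohex-3-en-1-yl]propanal | CC1=CC[C@@H](C(C)=C)[C@](C)(CCC=O)C1=O | intermediate
6 | 3-[(1S,6S)-1,3-dimethyl-2-oxo-6-(prop-1-en-2-yl)cyclohex-3-en-1-yl]propanenitrile | CC1=CC[C@@H](C(C)=C)[C@](C)(CCC#N)C1=O | intermediate
7 | 3-imino-11,12,13,14,15,16-hexanorlabd-7-en-9-one (N–H ketimine) | CC1=CC[C@H]2C(C)(C)C(=N)CC[C@]2(C)C1=O | intermediate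
8 | 11,12,13,14,15,16-hexanorlabd-7-ene-3,9-dione (5α-H, 10β-CH3, trans-fused) | CC1=CC[C@H]2C(C)(C)C(=O)CC[C@]2(C)C1=O | intermediate
9 | 3β-hydroxy-11,12,13,14,15,16-hexanorlabd-7-en-9-one | CC1=CC[C@H]2C(C)(C)[C@@H](O)CC[C@]2(C)C1=O | intermediate
10 | 3β-(tert-butyldimethylsilyloxy)-11,12,13,14,15,16-hexanorlabd-7-en-9-one | CC1=CC[C@H]2C(C)(C)[C@@H](O[Si](C)(C)C(C)(C)C)CC[C@]2(C)C1=O | intermediate
11 | (4-bromobut-1-yn-1-yl)trimethylsilane | C[Si](C)(C)C#CCCBr | starting material
12 | [4-(trimethylsilyl)but-3-yn-1-yl]magnesium bromide | C[Si](C)(C)C#CCC[Mg]Br | intermediate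
13 | 3β-(tert-butyldimethylsilyloxy)-14-(trimethylsilyl)-15,16-dinor-9-epi-labd-7-en-13-yn-9-ol (9β-OH, chain α; expected major epimer) | CC1=CC[C@H]2C(C)(C)[C@@H](O[Si](C)(C)C(C)(C)C)CC[C@]2(C)[C@@]1(CCC#C[Si](C)(C)C)O | intermediate
14 | 3β-(tert-butyldimethylsilyloxy)-14-(trimethylsilyl)-15,16-dinorlabd-8-en-13-yn-7-one | CC1=C(CCC#C[Si](C)(C)C)[C@@]2(C)CC[C@H](O[Si](C)(C)C(C)(C)C)C(C)(C)[C@@H]2CC1=O | intermediate
15 | 3β-(tert-butyldimethylsilyloxy)-15,16-dinorlabd-8-en-13-yn-7-one | CC1=C(CCC#C)[C@@]2(C)CC[C@H](O[Si](C)(C)C(C)(C)C)C(C)(C)[C@@H]2CC1=O | intermediate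
16 | 8α,9α-epoxy-3β-(tert-butyldimethylsilyloxy)-15,16-dinorlabd-13-yn-7-one | C[C@]12O[C@@]1(CCC#C)[C@@]3(C)CC[C@H](O[Si](C)(C)C(C)(C)C)C(C)(C)[C@@H]3CC2=O | intermediate
17 | C7 hydrazone of 16 | C[C@]12O[C@@]1(CCC#C)[C@@]3(C)CC[C@H](O[Si](C)(C)C(C)(C)C)C(C)(C)[C@@H]3CC2=NN | intermediate
18 | 7-diazenyl-3β-(tert-butyldimethylsilyloxy)-15,16-dinorlabd-7-en-13-yn-9α-ol | CC1=C(N=N)C[C@H]2C(C)(C)[C@@H](O[Si](C)(C)C(C)(C)C)CC[C@]2(C)[C@]1(CCC#C)O | intermediate
19 | 3β-(tert-butyldimethylsilyloxy)-15,16-dinorlabd-7-en-13-yn-9α-ol | CC1=CC[C@H]2C(C)(C)[C@@H](O[Si](C)(C)C(C)(C)C)CC[C@]2(C)[C@]1(CCC#C)O | intermediate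
20 | (13E)-14-(dimethylalumanyl)-15-norlabda-7,13-diene 9α-O-dimethylaluminium alkoxide, 3β-silyl ether | CC1=CC[C@H]2C(C)(C)[C@@H](O[Si](C)(C)C(C)(C)C)CC[C@]2(C)[C@]1(CC/C(C)=C/[Al](C)C)O[Al](C)C | intermediate
21 | 3β-(tert-butyldimethylsilyloxy)-9α-hydroxylabda-7,13E-dien-15-oic acid | CC1=CC[C@H]2C(C)(C)[C@@H](O[Si](C)(C)C(C)(C)C)CC[C@]2(C)[C@]1(CC/C(C)=C/C(=O)O)O | intermediate
22 | benzoic mixed anhydride of 23 | CC1=CC[C@H]2C(C)(C)[C@@H](O[Si](C)(C)C(C)(C)C)CC[C@]2(C)[C@]1(CC/C(C)=C/C(=O)OC(=O)c1ccccc1)OC(=O)c1ccccc1 | intermediate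
23 | 9α-benzoyloxy-3β-(tert-butyldimethylsilyloxy)labda-7,13E-dien-15-oic acid | CC1=CC[C@H]2C(C)(C)[C@@H](O[Si](C)(C)C(C)(C)C)CC[C@]2(C)[C@]1(CC/C(C)=C/C(=O)O)OC(=O)c1ccccc1 | intermediate
24 | 9α-benzoyloxy-3β-hydroxylabda-7,13E-dien-15-oic acid (CNP0288577.1) | CC1=CC[C@H]2C(C)(C)[C@@H](O)CC[C@]2(C)[C@]1(CC/C(C)=C/C(=O)O)OC(=O)c1ccccc1 | target

Total step count: 13. Longest linear sequence: 13 steps, from (R)-carvone 1 to 24.

**Steps most likely to fail**

Step 4. The tertiary C4 radical may be reduced (net hydrogenation of the isopropenyl group) or may add intermolecularly to the enone before it closes onto the nitrile. The fallback generates the same radical by a halogen-abstraction chain, in which the hydrogen-donor concentration can be set independently. It sets out from 6: Markovnikov hydrobromination of the isopropenyl group (HBr, AcOH, 0 °C, as for carvone hydrobromide) would give the tertiary bromide F1. Slow addition of (Me3Si)3SiH and AIBN in benzene at 80 °C would then effect the 6-exo-dig closure to ketimine 7, and acid hydrolysis as before would rejoin the route at 8.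

Step 9. Conjugate addition of hydroperoxide to the fully substituted, neopentyl β-carbon C9 may be too slow, and forcing it may erode the facial selectivity. The fallback replaces nucleophilic epoxidation of the enone by hydroxyl-directed electrophilic epoxidation of an electron-rich alkene. It sets out from 14: LiBH(s-Bu)3 in THF at −78 °C should deliver hydride equatorially to give the pseudoaxial 7α-allylic alcohol F2. VO(acac)2/t-BuOOH should epoxidise syn to that hydroxyl, which is also the less hindered α face, to give epoxy alcohol F3. Dess–Martin periodinane would give the silylated epoxy ketone F4, and K2CO3 in MeOH would remove the alkynyl silyl group to rejoin at 16.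

Step 12. Acylation of the most hindered hydroxyl of the molecule may stall while benzoyl chloride is consumed at the carboxylate. The fallback acylates the neutral alcohol with a far stronger electrophile on an ester-protected substrate. It sets out from 21: Me3SiCHN2 in toluene–MeOH would give the methyl ester F5. Benzoyl triflate with pyridine in CH2Cl2 at −78 °C would give the 9-benzoate F6. Me3SnOH in 1,2-dichloroethane at 70 °C, which cleaves methyl esters but not a hindered tertiary benzoate, would rejoin at 23.

**Further compounds**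
F1 | step 4 | 3-[(1S,6R)-6-(2-bromopropan-2-yl)-1,3-dimethyl-2-oxocyclohex-3-en-1-yl]propanenitrile (same spatial arrangement as in 6) | CC1=CC[C@@H](C(C)(C)Br)[C@](C)(CCC#N)C1=O
F2 | step 9 | 3β-(tert-butyldimethylsilyloxy)-14-(trimethylsilyl)-15,16-dinorlabd-8-en-13-yn-7α-ol | CC1=C(CCC#C[Si](C)(C)C)[C@@]2(C)CC[C@H](O[Si](C)(C)C(C)(C)C)C(C)(C)[C@@H]2C[C@H]1O
F3 | step 9 | 8α,9α-epoxy-3β-(tert-butyldimethylsilyloxy)-14-(trimethylsilyl)-15,16-dinorlabd-13-yn-7α-ol | C[C@]12O[C@@]1(CCC#C[Si](C)(C)C)[C@@]3(C)CC[C@H](O[Si](C)(C)C(C)(C)C)C(C)(C)[C@@H]3C[C@H]2O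
F4 | step 9 | 8α,9α-epoxy-3β-(tert-butyldimethylsilyloxy)-14-(trimethylsilyl)-15,16-dinorlabd-13-yn-7-one | C[C@]12O[C@@]1(CCC#C[Si](C)(C)C)[C@@]3(C)CC[C@H](O[Si](C)(C)C(C)(C)C)C(C)(C)[C@@H]3CC2=O
F5 | step 12 | methyl 3β-(tert-butyldimethylsilyloxy)-9α-hydroxylabda-7,13E-dien-15-oate | CC1=CC[C@H]2C(C)(C)[C@@H](O[Si](C)(C)C(C)(C)C)CC[C@]2(C)[C@]1(CC/C(C)=C/C(=O)OC)O
F6 | step 12 | methyl 9α-benzoyloxy-3β-(tert-butyldimethylsilyloxy)labda-7,13E-dien-15-oate | CC1=CC[C@H]2C(C)(C)[C@@H](O[Si](C)(C)C(C)(C)C)CC[C@]2(C)[C@]1(CC/C(C)=C/C(=O)OC)OC(=O)c1ccccc1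
A1 | direct plan | (S)-4,7a-dimethyl-2,3,7,7a-tetrahydro-1H-indene-1,5(6H)-dione | CC1=C2CCC(=O)[C@@]2(C)CCC1=O
A2 | direct plan | 8α-acryloyl-4,4,10-trimethyl-5α-hydrindane-3β,8β-diol | CC1(C)[C@@H]2CC[C@@](O)(C(=O)C=C)[C@@]2(C)CC[C@@H]1O
A3 | direct plan | methyl 3β,9α-dihydroxy-8-oxo-17-norlabd-13E-en-15-oate | O=C1CC[C@H]2C(C)(C)[C@@H](O)CC[C@]2(C)[C@]1(CC/C(C)=C/C(=O)OC)O
A4 | direct plan | methyl 3β,9α-bis(benzoyloxy)labda-7,13E-dien-15-oate | CC1=CC[C@H]2C(C)(C)[C@@H](OC(=O)c3ccccc3)CC[C@]2(C)[C@]1(CC/C(C)=C/C(=O)OC)OC(=O)c1ccccc1
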